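**Retrosynthetic overview**

1. Locants are germacrane locants: ring A is the ten-membered carbocycle C1–C10 (C1=C10 with C14 = CO2Me on C10, oxiranes C2–C3 and C4–C5, C15 = methyl on C4); ring B is the γ-lactone O–C6–C7–C11–C12 with the exo-methylene C13.
2. Last ring: the C4–C5 oxirane, by epoxidation of the (4Z)-alkene of the bicyclic macrolactone from its open face.
3. Key disconnection C5–C6: the macrolactone comes from an acyclic chain with an aldehyde at C6 and a (Z)-alkenyl iodide at C5; a Ni/Cr-mediated alkenyl–aldehyde coupling closes ring A, and in the same operation the C6 alkoxide closes ring B on the C12 methyl ester, C6 being set by C7/C8.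
4. Enabling feature: C6 is the lactone carbinol carbon, and its neighbour C5 is, one oxidation level below the oxirane, the CH end of the trisubstituted C4=C5 alkene, so C5–C6 is an alkenyl–carbinol bond with the C12 ester γ to the new alkoxide; the cis-2,3-oxirane, the Z alkene and the cis disposition of C2 and C9 on C1=C10 fold C1–C5 into a turn towards C6.
5. The chain is joined at C9–C10 from an alkenylmagnesium (C1–C5/C10/C14 iodoenoate, from propargyl alcohol via a Sharpless cis-epoxidation) and a C6–C9/C11–C13 aldehyde (indium allylation of (R)-glyceraldehyde acetonide, then esterification with the Sharpless-derived epoxyangelic acid); ring order: the two early oxiranes, then rings A and B together, then the C4–C5 oxirane.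

Key step: step 18

Remark: the target is read as 2R,3R,4R,5R,6S,7R,8S,9R with a (2S,3S)-epoxyangelate and C2 cis to C9 on C1=C10; CIP descriptors of intermediates change with substituent priorities while the spatial arrangement at each centre stays that of the target; 2-[(4-methoxyphenyl)methoxy]acetaldehyde and (4R)-2,2-dimethyl-1,3-dioxolane-4-carbaldehyde are taken as commercial.

**Route**

Step 1
Reactants: 1 prop-2-yn-1-ol
Product: 3 (2Z)-3-iodo-2-methylprop-2-en-1-ol, via alkenylmagnesium alkoxide 2 (not isolated)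
Conditions: MeMgBr (2.5 equiv), CuI (10 mol%), THF, −10 °C → rt; then I2, −78 → 0 °C
Reagents that add atoms: methylmagnesium bromide C[Mg]Br; iodine II
Why: Copper-catalysed anti-carbomagnesiation of the propargylic alkoxide (five-membered magnesium chelate) places methyl on the internal carbon and magnesium cis to CH2O, and iodinolysis with retention should give the Z iodide that becomes C3–C5 and C15.

Step 2
Reactants: 3 (2Z)-3-iodo-2-methylprop-2-en-1-ol
Product: 4 (2Z)-3-iodo-2-methylprop-2-enal
Conditions: MnO2 (15 equiv), CH2Cl2, rt, dark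
Reagents that add atoms: none
Why: Heterogeneous allylic oxidation with MnO2 stops at the enal and, being neutral, should leave the Z geometry and the C–I bond intact.

Step 3
Reactants: 4 (2Z)-3-iodo-2-methylprop-2-enal; 5 methyl 2-[bis(2,2,2-trifluoroethoxy)phosphoryl]acetate
Product: 6 methyl (2Z,4Z)-5-iodo-4-methylpenta-2,4-dienoate
Conditions: KN(SiMe3)2, 18-crown-6, THF, −78 °C
Reagents that add atoms: none
Why: Still–Gennari olefination, in which the electron-poor phosphonate eliminates under kinetic control, should give the (2Z)-enoate whose C2=C3 geometry later becomes the cis-oxirane.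

Step 4
Reactants: 6 methyl (2Z,4Z)-5-iodo-4-methylpenta-2,4-dienoate
Product: 7 (2Z,4Z)-5-iodo-4-methylpenta-2,4-dien-1-ol
Conditions: iBu2AlH (2.2 equiv), CH2Cl2, −78 °C; aqueous tartrate work-up
Reagents that add atoms: none
Why: 1,2-Reduction of the ester by the aluminium hydride at low temperature should give the allylic alcohol without touching the alkenyl iodide or either double-bond geometry.

Step 5
Reactants: 7 (2Z,4Z)-5-iodo-4-methylpenta-2,4-dien-1-ol
Product: 8 [(2R,3S)-3-[(1Z)-1-iodoprop-1-en-2-yl]oxiran-2-yl]methanol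
Conditions: Ti(OiPr)4 (0.2 equiv), D-(−)-diethyl tartrate (0.24 equiv), tBuOOH, 4 Å MS, CH2Cl2, −20 °C
Reagents that add atoms: tert-butyl hydroperoxide CC(C)(C)OO
Why: Sharpless asymmetric epoxidation acts only on the alkene allylic to the hydroxyl, and the D-(−)-tartrate directs oxygen to the face that gives the (2R,3S) cis-oxirane (C2 and C3 of the target) by reagent control.

Step 6
Reactants: 8 [(2R,3S)-3-[(1Z)-1-iodoprop-1-en-2-yl]oxiran-2-yl]methanol
Product: 9 (2S,3S)-3-[(1Z)-1-iodoprop-1-en-2-yl]oxirane-2-carbaldehyde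
Conditions: PhI(OAc)2 (1.1 equiv), TEMPO (10 mol%), CH2Cl2, 0 °C → rt
Reagents that add atoms: none
Why: Oxoammonium (TEMPO) oxidation of the primary alcohol under non-basic conditions should give the cis-epoxy aldehyde without epimerisation at C2.

Step 7
Reactants: 9 (2S,3S)-3-[(1Z)-1-iodoprop-1-en-2-yl]oxirane-2-carbaldehyde; 10 methyl 2-(triphenyl-λ5-phosphanylidene)acetate
Product: 12 methyl (2Z)-2-iodo-3-[(2R,3S)-3-[(1Z)-1-iodoprop-1-en-2-yl]oxiran-2-yl]prop-2-enoate, via iodo ylide 11 (not isolated)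
Conditions: 10, N-iodosuccinimide, CH2Cl2, −20 °C; then 9, −20 °C → rt
Reagents that add atoms: N-iodosuccinimide O=C1CCC(=O)N1I
Why: Wittig olefination with the iodo-substituted stabilised ylide, made in the flask by iodination of the parent ylide, should place the ester trans to C2 as required for C1=C10 and leave iodine on C10 for the fragment union.

Step 8
Reactants: 13 angelic acid, (2Z)-2-methylbut-2-enoic acid
Product: 14 (2Z)-2-methylbut-2-en-1-ol
Conditions: LiAlH4, Et2O, 0 °C
Reagents that add atoms: none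
Why: Hydride reduction of the carboxylic acid gives the allylic alcohol with the Z geometry unchanged.

Step 9
Reactants: 14 (2Z)-2-methylbut-2-en-1-ol
Product: 15 [(2R,3S)-2,3-dimethyloxiran-2-yl]methanol
Conditions: Ti(OiPr)4 (0.1 equiv), D-(−)-diethyl tartrate (0.12 equiv), tBuOOH, 4 Å MS, CH2Cl2, −20 °C
Reagents that add atoms: tert-butyl hydroperoxide CC(C)(C)OO
Why: Sharpless asymmetric epoxidation with the D-(−)-tartrate sets both oxirane centres of the side chain by reagent control, and the cis relation of the carbinol carbon and the C3 methyl follows from the Z alkene.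

Step 10
Reactants: 15 [(2R,3S)-2,3-dimethyloxiran-2-yl]methanol
Product: 16 (2S,3S)-2,3-dimethyloxirane-2-carboxylic acid
Conditions: PhI(OAc)2 (2.2 equiv), TEMPO (20 mol%), MeCN/H2O (1:1), rt
Reagents that add atoms: water O
Why: Oxoammonium oxidation through the aldehyde hydrate should give the glycidic acid without opening the electron-poor oxirane.

Step 11
Reactants: 17 2-[(4-methoxyphenyl)methoxy]acetaldehyde; 18 methyl prop-2-enoate
Product: 19 methyl 3-hydroxy-4-[(4-methoxyphenyl)methoxy]-2-methylidenebutanoate (racemic)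
Conditions: DABCO (0.5 equiv), 18 (excess), MeOH, rt
Reagents that add atoms: none
Why: Morita–Baylis–Hillman reaction of the activated α-alkoxy aldehyde with the acrylate gives the adduct, whose racemic carbinol centre is erased in step 12.

Step 12
Reactants: 19 methyl 3-hydroxy-4-[(4-methoxyphenyl)methoxy]-2-methylidenebutanoate
Product: 20 methyl (2Z)-2-(bromomethyl)-4-[(4-methoxyphenyl)methoxy]but-2-enoate
Conditions: N-bromosuccinimide, Me2S, CH2Cl2, 0 °C → rt
Reagents that add atoms: N-bromosuccinimide O=C1CCC(=O)N1Br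
Why: Bromination with allylic transposition (SN2' attack of bromide on the alkoxysulfonium salt) should give the 2-(bromomethyl)enoate with CH2Br cis to the C6 carbon.

Step 13
Reactants: 20 methyl (2Z)-2-(bromomethyl)-4-[(4-methoxyphenyl)methoxy]but-2-enoate; 21 (4R)-2,2-dimethyl-1,3-dioxolane-4-carbaldehyde
Product: 22 methyl (3S,4S)-4-[(4R)-2,2-dimethyl-1,3-dioxolan-4-yl]-4-hydroxy-3-{[(4-methoxyphenyl)methoxy]methyl}-2-methylidenebutanoate
Conditions: indium powder (In, 1.5 equiv), THF/H2O (1:1), rt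
Reagents that add atoms: none
Why: Barbier-type indium 2-(alkoxycarbonyl)allylation through a closed six-membered transition state should give from the Z bromide the syn relation of the new hydroxyl and the C6 carbon (sets C7), while Felkin–Anh attack anti to the dioxolane oxygen sets C8.

Step 14
Reactants: 22 methyl (3S,4S)-4-[(4R)-2,2-dimethyl-1,3-dioxolan-4-yl]-4-hydroxy-3-{[(4-methoxyphenyl)methoxy]methyl}-2-methylidenebutanoate; 16 (2S,3S)-2,3-dimethyloxirane-2-carboxylic acid
Product: 24 methyl (3S,4S)-4-[(4R)-2,2-dimethyl-1,3-dioxolan-4-yl]-4-{[(2S,3S)-2,3-dimethyloxirane-2-carbonyl]oxy}-3-{[(4-methoxyphenyl)methoxy]methyl}-2-methylidenebutanoate, via mixed anhydride 23 (not isolated)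
Conditions: 16, 2,4,6-trichlorobenzoyl chloride, Et3N, toluene, rt; then 22, DMAP, toluene, rt
Reagents that add atoms: none
Why: Yamaguchi esterification acylates the hindered C8 hydroxyl through the mixed anhydride under DMAP catalysis without touching any stereocentre.

Step 15
Reactants: 24 methyl (3S,4S)-4-[(4R)-2,2-dimethyl-1,3-dioxolan-4-yl]-4-{[(2S,3S)-2,3-dimethyloxirane-2-carbonyl]oxy}-3-{[(4-methoxyphenyl)methoxy]methyl}-2-methylidenebutanoate
Product: 26 methyl (3S,4S)-4-{[(2S,3S)-2,3-dimethyloxirane-2-carbonyl]oxy}-3-{[(4-methoxyphenyl)methoxy]methyl}-2-methylidene-5-oxopentanoate, via diol 25 (not isolated)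
Conditions: AcOH/H2O (4:1), 40 °C; evaporation; then NaIO4, THF/pH 7 buffer, 0 °C
Reagents that add atoms: none
Why: Acid hydrolysis of the terminal acetonide followed by periodate glycol cleavage unmasks C9 as the aldehyde and removes the auxiliary stereocentre, the PMB ether and the glycidic ester being stable to aqueous acetic acid.

Step 16
Reactants: 12 methyl (2Z)-2-iodo-3-[(2R,3S)-3-[(1Z)-1-iodoprop-1-en-2-yl]oxiran-2-yl]prop-2-enoate; 26 methyl (3S,4S)-4-{[(2S,3S)-2,3-dimethyloxirane-2-carbonyl]oxy}-3-{[(4-methoxyphenyl)methoxy]methyl}-2-methylidene-5-oxopentanoate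
Product: 29 acyclic C9 acetate with C6–OPMB and C5 iodide (dimethyl heptanedioate; full name in the list), via alkenylmagnesium chloride 27 (not isolated), via magnesium alkoxide 28 (not isolated)
Conditions: 12 (1.2 equiv), iPrMgCl·LiCl (1.2 equiv), THF, −78 °C, 15 min; then 26, −78 °C; then Ac2O (3 equiv), −78 → 0 °C
Reagents that add atoms: acetic anhydride CC(=O)OC(C)=O
Why: Iodine–magnesium exchange occurs only at the ester-activated C10–I bond at −78 °C, the alkenylmagnesium adds to the C9 aldehyde with retention of alkene geometry and anti to the C8 acyloxy group (polar Felkin–Anh model, sets C9), and the alkoxide is acetylated in the flask before the C8 acyl group can migrate.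

Step 17
Reactants: 29 acyclic C9 acetate with C6–OPMB and C5 iodide
Product: 31 acyclic C6 aldehyde with C5 iodide (full name in the list), via primary alcohol 30 (not isolated)
Conditions: DDQ (1.5 equiv), CH2Cl2/pH 7 buffer (10:1), 0 °C; aq. NaHCO3 wash; then PhI(OAc)2, TEMPO (20 mol%), CH2Cl2, 0 °C → rt
Reagents that add atoms: none
Why: Oxidative PMB cleavage under buffered neutral conditions followed at once by oxoammonium oxidation should give the C6 aldehyde before the γ-hydroxy ester can lactonise, and without base that could epimerise C7.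

Step 18
Reactants: 31 acyclic C6 aldehyde with C5 iodide
Product: 33 bicyclic macrolactone with the (4Z)-alkene (full name in the list), via ring-closed hydroxy ester 32 (not isolated)
Conditions: CrCl2 (10 equiv), NiCl2 (1 mol%), DMSO/THF (3:1), 2 mM (slow addition of 31), rt; aq. NH4Cl work-up; SiO2
Reagents that add atoms: none
Why: Zerovalent nickel, formed in the flask from NiCl2 and CrCl2, inserts into the single C5–I bond, the alkenyl group passes to trivalent chromium, and the alkenylchromium adds to the C6 aldehyde; the chromium alkoxide of 32 then attacks the C12 methyl ester on C7 and expels methoxide. The closest known reaction type is the Nozaki–Hiyama–Kishi macrocyclisation of alkenyl iodide–aldehydes to ten-membered carbocycles, followed by the lactonisation known for γ-oxido esters in chromium-mediated 2-(alkoxycarbonyl)allylations. Ring A closes 10-exo-trig (C5 onto C6=O) and ring B closes 5-exo-trig (O6 onto C12=O). The one new stereocentre, C6, is controlled by C7 and C8: Felkin–Anh addition with the C8 branch anti to the incoming alkenyl group, reinforced by 1,3-anti induction from the C8 acyloxy group, should give the 6,7-trans lactone. The step needs chemoselectivity, retention of the Z alkene and ring closure over oligomerisation: CrCl2 leaves enoate, acrylate, esters and oxiranes alone, trisubstituted alkenylchromium species keep their geometry, and high dilution together with the turn built by the cis-oxirane, the Z alkene and the cis-disposed C2/C9 on C1=C10 favours the ten-membered ring.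

Step 19
Reactants: 33 bicyclic macrolactone with the (4Z)-alkene
Product: 34 target CNP0077535.3
Conditions: dimethyldioxirane (1.2 equiv, acetone solution), CH2Cl2, −20 → 0 °C
Reagents that add atoms: dimethyldioxirane CC1(C)OO1
Why: Dioxirane epoxidation takes only the electron-rich trisubstituted C4=C5 alkene, and in the conformer that relieves allylic 1,3-strain at both C3 and C6 (H3 and H6 in the alkene plane) the ring bonds C3–C2 and C6–C7 lie on one face, so oxygen should arrive from the open face and give the (4R,5R) cis-oxirane.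

**Compound list**

1 | prop-2-yn-1-ol | C#CCO | starting material
2 | bromomagnesium (2Z)-3-(bromomagnesio)-2-methylprop-2-en-1-olate | C/C(CO[Mg]Br)=C/[Mg]Br | intermediate
3 | (2Z)-3-iodo-2-methylprop-2-en-1-ol | C/C(CO)=C/I | intermediate
4 | (2Z)-3-iodo-2-methylprop-2-enal | C/C(C=O)=C/I | intermediate
5 | methyl 2-[bis(2,2,2-trifluoroethoxy)phosphoryl]acetate | COC(=O)CP(=O)(OCC(F)(F)F)OCC(F)(F)F | starting material
6 | methyl (2Z,4Z)-5-iodo-4-methylpenta-2,4-dienoate | COC(=O)/C=C\C(C)=C/I | intermediate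
7 | (2Z,4Z)-5-iodo-4-methylpenta-2,4-dien-1-ol | OC/C=C\C(C)=C/I | intermediate
8 | [(2R,3S)-3-[(1Z)-1-iodoprop-1-en-2-yl]oxiran-2-yl]methanol | OC[C@H]1O[C@H]1/C(C)=C\I | intermediate
9 | (2S,3S)-3-[(1Z)-1-iodoprop-1-en-2-yl]oxirane-2-carbaldehyde | O=C[C@H]1O[C@H]1/C(C)=C\I | intermediate
10 | methyl 2-(triphenyl-λ5-phosphanylidene)acetate | COC(=O)C=P(c1ccccc1)(c1ccccc1)c1ccccc1 | starting material
11 | methyl 2-iodo-2-(triphenyl-λ5-phosphanylidene)acetate | COC(=O)C(I)=P(c1ccccc1)(c1ccccc1)c1ccccc1 | intermediate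
12 | methyl (2Z)-2-iodo-3-[(2R,3S)-3-[(1Z)-1-iodoprop-1-en-2-yl]oxiran-2-yl]prop-2-enoate | COC(=O)/C(I)=C/[C@H]1O[C@H]1/C(C)=C\I | intermediate
13 | angelic acid, (2Z)-2-methylbut-2-enoic acid | C/C=C(/C)C(=O)O | starting material
14 | (2Z)-2-methylbut-2-en-1-ol | C/C=C(/C)CO | intermediate
15 | [(2R,3S)-2,3-dimethyloxiran-2-yl]methanol | OC[C@@]1(C)O[C@H]1C | intermediate
16 | (2S,3S)-2,3-dimethyloxirane-2-carboxylic acid | OC(=O)[C@@]1(C)O[C@H]1C | intermediate
17 | 2-[(4-methoxyphenyl)methoxy]acetaldehyde | COc1ccc(COCC=O)cc1 | starting material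
18 | methyl prop-2-enoate | C=CC(=O)OC | starting material
19 | methyl 3-hydroxy-4-[(4-methoxyphenyl)methoxy]-2-methylidenebutanoate (racemic) | COC(=O)C(=C)C(O)COCc1ccc(OC)cc1 | intermediate
20 | methyl (2Z)-2-(bromomethyl)-4-[(4-methoxyphenyl)methoxy]but-2-enoate | COC(=O)/C(CBr)=C/COCc1ccc(OC)cc1 | intermediate
21 | (4R)-2,2-dimethyl-1,3-dioxolane-4-carbaldehyde | O=C[C@H]1COC(C)(C)O1 | starting material
22 | methyl (3S,4S)-4-[(4R)-2,2-dimethyl-1,3-dioxolan-4-yl]-4-hydroxy-3-{[(4-methoxyphenyl)methoxy]methyl}-2-methylidenebutanoate | COc1ccc(COC[C@H](C(=C)C(=O)OC)[C@H](O)[C@H]2COC(C)(C)O2)cc1 | intermediate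
23 | (2S,3S)-2,3-dimethyloxirane-2-carboxylic 2,4,6-trichlorobenzoic anhydride | Clc1cc(Cl)c(C(=O)OC(=O)[C@@]2(C)O[C@H]2C)c(Cl)c1 | intermediate
24 | methyl (3S,4S)-4-[(4R)-2,2-dimethyl-1,3-dioxolan-4-yl]-4-{[(2S,3S)-2,3-dimethyloxirane-2-carbonyl]oxy}-3-{[(4-methoxyphenyl)methoxy]methyl}-2-methylidenebutanoate | COc1ccc(COC[C@H](C(=C)C(=O)OC)[C@H](OC(=O)[C@@]2(C)O[C@H]2C)[C@H]2COC(C)(C)O2)cc1 | intermediate
25 | methyl (3S,4S,5R)-4-{[(2S,3S)-2,3-dimethyloxirane-2-carbonyl]oxy}-5,6-dihydroxy-3-{[(4-methoxyphenyl)methoxy]methyl}-2-methylidenehexanoate | COc1ccc(COC[C@H](C(=C)C(=O)OC)[C@H](OC(=O)[C@@]2(C)O[C@H]2C)[C@H](O)CO)cc1 | intermediate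
26 | methyl (3S,4S)-4-{[(2S,3S)-2,3-dimethyloxirane-2-carbonyl]oxy}-3-{[(4-methoxyphenyl)methoxy]methyl}-2-methylidene-5-oxopentanoate | COc1ccc(COC[C@H](C(=C)C(=O)OC)[C@H](OC(=O)[C@@]2(C)O[C@H]2C)C=O)cc1 | intermediate
27 | methyl (2Z)-2-(chloromagnesio)-3-[(2R,3S)-3-[(1Z)-1-iodoprop-1-en-2-yl]oxiran-2-yl]prop-2-enoate | COC(=O)/C([Mg]Cl)=C/[C@H]1O[C@H]1/C(C)=C\I | intermediate
28 | chloromagnesium alkoxide of dimethyl (2E,3R,4S,5S)-4-{[(2S,3S)-2,3-dimethyloxirane-2-carbonyl]oxy}-3-hydroxy-2-({(2R,3S)-3-[(1Z)-1-iodoprop-1-en-2-yl]oxiran-2-yl}methylidene)-5-{[(4-methoxyphenyl)methoxy]methyl}-6-methylideneheptanedioate | COc1ccc(COC[C@H](C(=C)C(=O)OC)[C@H](OC(=O)[C@@]2(C)O[C@H]2C)[C@H](O[Mg]Cl)/C(C(=O)OC)=C\[C@H]2O[C@H]2/C(C)=C\I)cc1 | intermediate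
29 | dimethyl (2E,3R,4S,5S)-3-(acetyloxy)-4-{[(2S,3S)-2,3-dimethyloxirane-2-carbonyl]oxy}-2-({(2R,3S)-3-[(1Z)-1-iodoprop-1-en-2-yl]oxiran-2-yl}methylidene)-5-{[(4-methoxyphenyl)methoxy]methyl}-6-methylideneheptanedioate | COc1ccc(COC[C@H](C(=C)C(=O)OC)[C@H](OC(=O)[C@@]2(C)O[C@H]2C)[C@H](OC(C)=O)/C(C(=O)OC)=C\[C@H]2O[C@H]2/C(C)=C\I)cc1 | intermediate
30 | dimethyl (2E,3R,4S,5S)-3-(acetyloxy)-4-{[(2S,3S)-2,3-dimethyloxirane-2-carbonyl]oxy}-5-(hydroxymethyl)-2-({(2R,3S)-3-[(1Z)-1-iodoprop-1-en-2-yl]oxiran-2-yl}methylidene)-6-methylideneheptanedioate | OC[C@H](C(=C)C(=O)OC)[C@H](OC(=O)[C@@]1(C)O[C@H]1C)[C@H](OC(C)=O)/C(C(=O)OC)=C\[C@H]1O[C@H]1/C(C)=C\I | intermediate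
31 | dimethyl (2E,3R,4S,5R)-3-(acetyloxy)-4-{[(2S,3S)-2,3-dimethyloxirane-2-carbonyl]oxy}-5-formyl-2-({(2R,3S)-3-[(1Z)-1-iodoprop-1-en-2-yl]oxiran-2-yl}methylidene)-6-methylideneheptanedioate | O=C[C@H](C(=C)C(=O)OC)[C@H](OC(=O)[C@@]1(C)O[C@H]1C)[C@H](OC(C)=O)/C(C(=O)OC)=C\[C@H]1O[C@H]1/C(C)=C\I | intermediate
32 | ring-closed hydroxy diester (germacrane locants): ring A with 6R-hydroxyl, 7S carbon bearing C(=CH2)CO2Me, 8S-epoxyangelate, 9R-acetate, 1(10)E-enoate with C14 methyl ester, (2R,3S)-oxirane and (4Z)-alkene; formed as its chromium alkoxide | O[C@H]1[C@H](C(=C)C(=O)OC)[C@H](OC(=O)[C@@]2(C)O[C@H]2C)[C@H](OC(C)=O)/C(C(=O)OC)=C\[C@H]2O[C@H]2/C(C)=C\1 | intermediate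
33 | methyl (2R,3S,6R,7S,8S,9R)-9-acetoxy-8-{[(2S,3S)-2,3-dimethyloxirane-2-carbonyl]oxy}-2,3-epoxy-12-oxo-6,12-epoxygermacra-1(10)E,4Z,11(13)-trien-14-oate (germacrane locants; 6,7-trans lactone) | C=C1C(=O)O[C@H]2[C@H]1[C@H](OC(=O)[C@@]1(C)O[C@H]1C)[C@H](OC(C)=O)/C(C(=O)OC)=C\[C@H]1O[C@H]1/C(C)=C\2 | intermediate
34 | CNP0077535.3: methyl (2R,3R,4R,5R,6S,7R,8S,9R)-9-acetoxy-8-{[(2S,3S)-2,3-dimethyloxirane-2-carbonyl]oxy}-2,3:4,5-diepoxy-12-oxo-6,12-epoxygermacra-1(10)E,11(13)-dien-14-oate (germacrane locants) | C=C1C(=O)O[C@H]2[C@H]1[C@H](OC(=O)[C@@]1(C)O[C@H]1C)[C@H](OC(C)=O)/C(C(=O)OC)=C\[C@H]1O[C@H]1[C@]1(C)O[C@H]21 | target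

**Step count and risks**

Total step count: 19. Longest linear sequence: 11 steps (steps 1–7, then 16–19).

Steps most likely to fail:

Step 18. The ring closure is slow and dilute. During it the aldehyde may epimerise at C7 (α to the formyl group and allylic to the acrylate), the C11=C13 double bond may move into conjugation, or the C8 carboxylate may be lost by β-elimination. Zerovalent nickel may also ionise the vinyl oxirane or the allylic acetate, oligomerisation may outrun cyclisation, and facial control at C6 may be poor. The fallback removes the acidifying acrylate before the aldehyde is unveiled; it sets out from 29 and comes back at 33. Thia-Michael addition of thiophenol (PhSH, Et3N cat., CH2Cl2, 0 °C; the trisubstituted enoate is far less reactive) should give the C13 phenyl sulfide F1 as C11 epimers. DDQ cleavage of the PMB ether should give the primary alcohol F2, and Dess–Martin periodinane the aldehyde F3, whose C7–H is no longer allylic. Ring closure with CrCl2/NiCl2 as in step 18 should give, through the ring-closed hydroxy ester F4, the sulfide lactone F5. NaIO4 should give the sulfoxide F6, and thermal syn-elimination (toluene, 90 °C, CaCO3) should restore C11=C13 and return the route to 33.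

Step 16. The alkenylmagnesium may lose the C1=C10 geometry through its magnesium allenolate form, Felkin–Anh control at C9 may be weak, the α-acyloxy aldehyde may enolise, and the C8 acyl group may migrate in the alkoxide before acetylation. The fallback sets out from 12 and 26 and comes back at 29. It is a Barbier-type Ni/Cr-mediated coupling (CrCl2, NiCl2 cat., DMSO, rt): the alkenyl nucleophile is generated at the ester-activated C10–I bond in the presence of the aldehyde under non-basic conditions, and the chromium alkoxide does not promote acyl migration. It should give the C9 alcohol F7, and acetylation (Ac2O, pyridine, CH2Cl2, 0 °C) leads to 29.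

Step 19. Oxygen delivery to the macrocyclic alkene may show poor or reversed facial selectivity. The fallback, for the case that the wrong face is preferred, sets out from 33 and comes back at 34, and inverts the face sense by a halohydrin sequence. N-bromosuccinimide in THF/H2O should form the bromonium ion on the face that the dioxirane uses, and water opens it anti at the tertiary C4 to give the bromohydrin F8. Ag2O in CH2Cl2 should then close the oxirane by attack of the C4 oxygen on C5 with inversion and give 34.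

Further compounds
F1 | step 18 | C13 phenyl sulfide of 29 (thiophenol adduct at C11=C13, C11 epimers) | COc1ccc(COC[C@H](C(CSc2ccccc2)C(=O)OC)[C@H](OC(=O)[C@@]2(C)O[C@H]2C)[C@H](OC(C)=O)/C(C(=O)OC)=C\[C@H]2O[C@H]2/C(C)=C\I)cc1
F2 | step 18 | primary alcohol from F1 (C6–OH, C13 phenyl sulfide) | OC[C@H](C(CSc1ccccc1)C(=O)OC)[C@H](OC(=O)[C@@]1(C)O[C@H]1C)[C@H](OC(C)=O)/C(C(=O)OC)=C\[C@H]1O[C@H]1/C(C)=C\I
F3 | step 18 | C6 aldehyde with C13 phenyl sulfide | O=C[C@H](C(CSc1ccccc1)C(=O)OC)[C@H](OC(=O)[C@@]1(C)O[C@H]1C)[C@H](OC(C)=O)/C(C(=O)OC)=C\[C@H]1O[C@H]1/C(C)=C\I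
F4 | step 18 | ring-closed hydroxy ester with C13 phenyl sulfide (formed as its chromium alkoxide) | O[C@H]1[C@H](C(CSc2ccccc2)C(=O)OC)[C@H](OC(=O)[C@@]2(C)O[C@H]2C)[C@H](OC(C)=O)/C(C(=O)OC)=C\[C@H]2O[C@H]2/C(C)=C\1
F5 | step 18 | macrolactone with 13-phenylsulfanyl group (11,13-dihydro-33 sulfide) | C(Sc1ccccc1)C1C(=O)O[C@H]2[C@H]1[C@H](OC(=O)[C@@]1(C)O[C@H]1C)[C@H](OC(C)=O)/C(C(=O)OC)=C\[C@H]1O[C@H]1/C(C)=C\2
F6 | step 18 | macrolactone with 13-phenylsulfinyl group (sulfoxide of F5) | C(S(=O)c1ccccc1)C1C(=O)O[C@H]2[C@H]1[C@H](OC(=O)[C@@]1(C)O[C@H]1C)[C@H](OC(C)=O)/C(C(=O)OC)=C\[C@H]1O[C@H]1/C(C)=C\2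
F7 | step 16 | C9 alcohol, dimethyl (2E,3R,4S,5S)-4-{[(2S,3S)-2,3-dimethyloxirane-2-carbonyl]oxy}-3-hydroxy-2-({(2R,3S)-3-[(1Z)-1-iodoprop-1-en-2-yl]oxiran-2-yl}methylidene)-5-{[(4-methoxyphenyl)methoxy]methyl}-6-methylideneheptanedioate | COc1ccc(COC[C@H](C(=C)C(=O)OC)[C@H](OC(=O)[C@@]2(C)O[C@H]2C)[C@H](O)/C(C(=O)OC)=C\[C@H]2O[C@H]2/C(C)=C\I)cc1
F8 | step 19 | (4S,5S)-5-bromo-4-hydroxy-4,5-dihydro derivative of 33 (bromohydrin, germacrane locants) | C=C1C(=O)O[C@H]2[C@H]1[C@H](OC(=O)[C@@]1(C)O[C@H]1C)[C@H](OC(C)=O)/C(C(=O)OC)=C\[C@H]1O[C@H]1[C@](C)(O)[C@H]2Br
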